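**Retrosynthetic overview**

1. Target ⇐ radical denitration of a β‑aryl nitroalkane ⇐ new Friedel–Crafts conjugate addition of 2,4‑diformylphloroglucinol to a trisubstituted nitroalkene (sets the benzylic stereocentre; arene attached last).
2. Nitroalkene ⇐ Henry reaction/dehydration of the ring A aldehyde ⇐ DIBAL reduction of a diol ester.
3. Key step: both tertiary C–O bonds, and the ring carbinol stereocentre, by double oxymercuration–demercuration of a diene ester.
4. Diene ester ⇐ reductive 1,3‑transposition of an allylic alcohol (sets the trans ring fusion) ⇐ dienone ester (conjugate reduction sets the ester‑bearing carbon).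
5. Ring order: ring B is bought as (S)‑carvone; ring A is annulated by a chiral‑imine Michael addition/aldol condensation with ethyl 4‑oxohex‑2‑ynoate (sets the quaternary carbon).

Assumption and locants: 2,4‑diformylphloroglucinol is purchased; locants follow eudesmane numbering (C10 angular‑methyl carbon, C5 ring‑fusion CH, C4 ring carbinol carbon, C7 carries the C11 side chain, C1 carries the benzylic carbon C1′, C2′ is its chain neighbour).

**Step 1**
Reactants: 1 (S)‑(+)‑carvone
Product: 2 (2S,5S)‑dihydrocarvone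
Conditions: Zn, KOH, EtOH/H2O, reflux
Reagents that add atoms: none
Why: Dissolving‑metal conjugate reduction of the enone leaves the isopropenyl group and the carvone stereocentre untouched, and the new methyl‑bearing centre (trans major) is irrelevant because it becomes sp2 in step 3.

**Step 2**
Reactants: 3 ethyl propiolate; 4 N‑methoxy‑N‑methylpropanamide
Product: 5 ethyl 4‑oxohex‑2‑ynoate
Conditions: LiN(SiMe3)2, THF, −78 °C; then 4, −78 → −40 °C; 1 M HCl
Reagents that add atoms: none
Why: Weinreb ketone synthesis, in which the lithium acetylide of the propiolate acylates once because the chelated tetrahedral adduct survives until the acidic quench; no stereocentre is formed.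

**Step 3**
Reactants: 2 (2S,5S)‑dihydrocarvone; 5 ethyl 4‑oxohex‑2‑ynoate; 6 (S)‑1‑phenylethylamine
Product: 9 dienone ester (ring A fused to ring B), via imine 7 (not isolated), via diketo ester 8 (not isolated)
Conditions: 6, TsOH (cat.), PhMe, reflux, Dean–Stark; then 5, THF, 0 → 25 °C; 10% aq. AcOH; then NaOEt (0.5 equiv), EtOH, 25 °C
Reagents that add atoms: none
Why: d'Angelo chiral‑imine Michael addition, in which the secondary enamine tautomer of 7 adds through an aza‑ene transition state to the alkyne carbon β to the ketone on the face dictated by the (S)‑phenylethyl group, setting C10 with the methyl cis to the isopropenyl group, after which hydrolysis, ethoxide‑mediated E/Z equilibration and intramolecular aldol condensation (Robinson‑type annulation) close ring A.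

**Step 4**
Reactants: 9 dienone ester
Product: 11 allylic alcohol ester, via keto ester 10 (not isolated)
Conditions: Zn, AcOH, 0 → 25 °C; filter, evaporate; then NaBH4, CeCl3·7H2O, MeOH, −20 °C
Reagents that add atoms: none
Why: Zinc/acetic acid reduces only the doubly activated γ‑oxo‑enoate double bond and C1 is protonated from the face opposite the angular methyl (ester cis to that methyl), then Luche 1,2‑reduction delivers hydride to C3 from the same open face so the C3 hydroxyl is cis to the angular methyl.

**Step 5**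
Reactants: 11 allylic alcohol ester
Product: 14 diene ester (trans‑fused), via sulfonylhydrazine 12 (not isolated), via allylic diazene 13 (not isolated)
Conditions: 2‑nitrobenzenesulfonylhydrazide, PPh3, DEAD, N‑methylmorpholine, −30 → 23 °C
Reagents that add atoms: none
Why: Myers reductive 1,3‑transposition, in which Mitsunobu displacement inverts C3, loss of sulfinic acid gives the diazene, and its suprafacial retro‑ene loss of N2 delivers hydrogen to C5 on the face opposite the angular methyl (trans ring fusion) while the alkene moves to C3=C4.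

**Step 6**
Reactants: 14 diene ester
Product: 16 diol ester, via bis‑organomercurial 15 (not isolated)
Conditions: Hg(OAc)2 (2.5 equiv), THF/H2O 1:1, 25 °C; then NaBH4, 3 M NaOH, 0 °C
Reagents that add atoms: water, O
Why: Markovnikov oxymercuration–demercuration of both alkenes, in which the ring mercurinium ion forms on the face opposite the angular methyl and water opens it trans‑diaxially at the tertiary carbon (Fürst–Plattner), so the C4 hydroxyl is axial and cis to the C10 methyl, while the isopropenyl group gives the achiral C11 carbinol.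

**Step 7**
Reactants: 16 diol ester
Product: 17 diol aldehyde
Conditions: i‑Bu2AlH (3.5 equiv), CH2Cl2, −78 °C; MeOH; aq. potassium sodium tartrate
Reagents that add atoms: none
Why: Low‑temperature DIBAL reduction of the hindered ester stops at the aluminium hemiacetal, which gives the aldehyde on work‑up without touching the tertiary alkoxides or epimerising C1.

**Step 8**
Reactants: 17 diol aldehyde; 18 2‑methyl‑1‑nitropropane
Product: 20 nitroalkene, via nitro alcohol 19 (not isolated)
Conditions: 18 (3 equiv), DBU (0.2 equiv), THF, 0 °C; then DCC, CuCl (cat.), Et2O/THF, 25 °C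
Reagents that add atoms: none
Why: Henry (nitroaldol) addition followed by DCC/CuCl dehydration of the β‑nitro alcohol gives the trisubstituted nitroalkene (mainly E, C1 cis to the isopropyl group), and the tertiary alcohols do not react.

**Step 9**
Reactants: 20 nitroalkene; 21 2,4‑diformylphloroglucinol
Product: 22 nitro adduct (epimers at C2′)
Conditions: 21 (1.5 equiv), 1‑[3,5‑bis(trifluoromethyl)phenyl]‑3‑[2‑(dimethylamino)ethyl]thiourea (20 mol%), CH2Cl2/PhMe, 25–40 °C
Reagents that add atoms: none
Why: Proposed new method: bifunctional thiourea–amine catalysed Friedel–Crafts conjugate addition in which the amine deprotonates the vinylogous acid 21 (carbon‑nucleophilic at its only free ring position) and the thiourea binds the nitro group, while allylic 1,3‑strain between the cis isopropyl group and the C1 substituents holds C1–H in the alkene plane so the arene adds to C1′ anti to the quaternary C10 side and gives the (S)‑benzylic centre; the closest known reactions are thiourea‑ or base‑catalysed Friedel–Crafts/Michael additions of naphthols, sesamol and cyclic 1,3‑dicarbonyls to nitroalkenes.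

**Step 10**
Reactants: 22 nitro adduct
Product: 23 target
Conditions: Bu3SnH (5 equiv), AIBN (0.5 equiv), PhMe, 110 °C
Reagents that add atoms: none
Why: Radical denitration (Ono conditions), in which stannyl radical addition to the nitro group and C–N fragmentation give a secondary alkyl radical that takes hydrogen from the tin hydride, erasing the nitro‑bearing centre without touching C1′.

**Compound list**

1 | (S)‑(+)‑carvone, (5S)‑2‑methyl‑5‑(prop‑1‑en‑2‑yl)cyclohex‑2‑en‑1‑one | CC1=CC[C@@H](CC1=O)C(C)=C | starting material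
2 | (2S,5S)‑dihydrocarvone, (2S,5S)‑2‑methyl‑5‑(prop‑1‑en‑2‑yl)cyclohexan‑1‑one (trans; minor 2R epimer tolerated) | C[C@H]1CC[C@H](C(C)=C)CC1=O | intermediate
3 | ethyl propiolate | CCOC(=O)C#C | starting material
4 | N‑methoxy‑N‑methylpropanamide | CCC(=O)N(C)OC | starting material
5 | ethyl 4‑oxohex‑2‑ynoate | CCOC(=O)C#CC(=O)CC | intermediate
6 | (S)‑1‑phenylethylamine | C[C@H](N)c1ccccc1 | starting material
7 | imine, (1S)‑N‑[(5S)‑2‑methyl‑5‑(prop‑1‑en‑2‑yl)cyclohexylidene]‑1‑phenylethanamine (reacts as its secondary enamine) | CC1CC[C@H](C(C)=C)CC1=N[C@@H](C)c1ccccc1 | intermediate (not isolated)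
8 | diketo ester, ethyl 2‑[(1R,4S)‑1‑methyl‑2‑oxo‑4‑(prop‑1‑en‑2‑yl)cyclohexyl]‑4‑oxohex‑2‑enoate (E/Z mixture) | CCOC(=O)C(=CC(=O)CC)[C@@]1(C)CC[C@H](C(C)=C)CC1=O | intermediate (not isolated)
9 | dienone ester, ethyl (6S,8aS)‑4,8a‑dimethyl‑3‑oxo‑6‑(prop‑1‑en‑2‑yl)‑3,5,6,7,8,8a‑hexahydronaphthalene‑1‑carboxylate (angular methyl cis to isopropenyl) | CCOC(=O)C1=CC(=O)C(C)=C2C[C@@H](C(C)=C)CC[C@]12C | intermediate
10 | keto ester, ethyl (1S,6S,8aR)‑4,8a‑dimethyl‑3‑oxo‑6‑(prop‑1‑en‑2‑yl)‑1,2,3,5,6,7,8,8a‑octahydronaphthalene‑1‑carboxylate (C1 ester cis to C10 methyl) | CCOC(=O)[C@H]1CC(=O)C(C)=C2C[C@@H](C(C)=C)CC[C@]12C | intermediate (not isolated)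
11 | allylic alcohol ester, ethyl (1S,3R,6S,8aR)‑3‑hydroxy‑4,8a‑dimethyl‑6‑(prop‑1‑en‑2‑yl)‑1,2,3,5,6,7,8,8a‑octahydronaphthalene‑1‑carboxylate (C3 hydroxyl cis to C10 methyl) | CCOC(=O)[C@H]1C[C@@H](O)C(C)=C2C[C@@H](C(C)=C)CC[C@]12C | intermediate
12 | sulfonylhydrazine, C3‑inverted N‑alkyl‑N‑(2‑nitrophenylsulfonyl)hydrazine of 11 (nitrogen on the face opposite the C10 methyl) | CCOC(=O)[C@H]1C[C@H](N(N)S(=O)(=O)c3ccccc3[N+](=O)[O-])C(C)=C2C[C@@H](C(C)=C)CC[C@]12C | intermediate (not isolated)
13 | allylic diazene, C3 monoalkyl diazene (N=NH on the face opposite the C10 methyl) | CCOC(=O)[C@H]1C[C@H](N=N)C(C)=C2C[C@@H](C(C)=C)CC[C@]12C | intermediate (not isolated)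
14 | diene ester, ethyl (1S,4aR,6S,8aS)‑4,8a‑dimethyl‑6‑(prop‑1‑en‑2‑yl)‑1,2,4a,5,6,7,8,8a‑octahydronaphthalene‑1‑carboxylate (trans ring fusion) | CCOC(=O)[C@H]1CC=C(C)[C@H]2C[C@@H](C(C)=C)CC[C@]12C | intermediate
15 | bis‑organomercurial, diol ester carrying AcOHg at C3 (trans‑diaxial to the C4 hydroxyl) and on the side‑chain CH2 | CCOC(=O)[C@H]1C[C@H]([Hg]OC(C)=O)[C@@](C)(O)[C@H]2C[C@@H](C(C)(O)C[Hg]OC(C)=O)CC[C@]12C | intermediate (not isolated)
16 | diol ester, ethyl (1S,4R,4aS,6S,8aS)‑4‑hydroxy‑6‑(2‑hydroxypropan‑2‑yl)‑4,8a‑dimethyldecahydronaphthalene‑1‑carboxylate | CCOC(=O)[C@H]1CC[C@@](C)(O)[C@H]2C[C@@H](C(C)(C)O)CC[C@]12C | intermediate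
17 | diol aldehyde, (1S,4R,4aS,6S,8aS)‑4‑hydroxy‑6‑(2‑hydroxypropan‑2‑yl)‑4,8a‑dimethyldecahydronaphthalene‑1‑carbaldehyde | O=C[C@H]1CC[C@@](C)(O)[C@H]2C[C@@H](C(C)(C)O)CC[C@]12C | intermediate
18 | 2‑methyl‑1‑nitropropane | CC(C)C[N+](=O)[O-] | starting material
19 | nitro alcohol, 1‑hydroxy‑3‑methyl‑2‑nitrobutyl group on C1 of the diol decalin (diastereomer mixture at the two new carbons) | CC(C)C([N+](=O)[O-])C(O)[C@H]1CC[C@@](C)(O)[C@H]2C[C@@H](C(C)(C)O)CC[C@]12C | intermediate (not isolated)
20 | nitroalkene, (1R,4R,4aS,6S,8aR)‑4‑hydroxy‑6‑(2‑hydroxypropan‑2‑yl)‑4,8a‑dimethyl‑1‑(3‑methyl‑2‑nitrobut‑1‑en‑1‑yl)decahydronaphthalene (mainly E) | CC(C)C(=C[C@H]1CC[C@@](C)(O)[C@H]2C[C@@H](C(C)(C)O)CC[C@]12C)[N+](=O)[O-] | intermediate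
21 | 2,4‑diformylphloroglucinol, 2,4,6‑trihydroxybenzene‑1,3‑dicarbaldehyde | O=Cc1c(O)cc(O)c(C=O)c1O | starting material
22 | nitro adduct, 2,4,6‑trihydroxy‑5‑{(1S)‑1‑[(1R,4R,4aS,6S,8aR)‑4‑hydroxy‑6‑(2‑hydroxypropan‑2‑yl)‑4,8a‑dimethyldecahydronaphthalen‑1‑yl]‑3‑methyl‑2‑nitrobutyl}benzene‑1,3‑dicarbaldehyde (epimers at the nitro carbon) | CC(C)C([N+](=O)[O-])[C@H](c1c(O)c(C=O)c(O)c(C=O)c1O)[C@H]1CC[C@@](C)(O)[C@H]2C[C@@H](C(C)(C)O)CC[C@]12C | intermediate
23 | target, 2,4,6‑trihydroxy‑5‑{(1S)‑1‑[(1R,4R,4aS,6S,8aR)‑4‑hydroxy‑6‑(2‑hydroxypropan‑2‑yl)‑4,8a‑dimethyldecahydronaphthalen‑1‑yl]‑3‑methylbutyl}benzene‑1,3‑dicarbaldehyde | CC(C)C[C@H](c1c(O)c(C=O)c(O)c(C=O)c1O)[C@H]1CC[C@@](C)(O)[C@H]2C[C@@H](C(C)(C)O)CC[C@]12C | target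

**Step count and risks**

Total: 10 steps. Longest linear sequence: 9 steps (1 → 2 → 9 → 11 → 14 → 16 → 17 → 20 → 22 → 23).

Most likely to fail, step 9 (the proposed new Friedel–Crafts addition): the doubly formylated phenol is a weak carbon nucleophile, the adduct can revert, and the diastereoselectivity rests on an allylic‑strain model. The fallback sets out from 20 and comes back at 22. Phloroglucinol itself, a strong and well‑precedented Friedel–Crafts donor toward nitroalkenes, is added (Et3N or the same thiourea, CH2Cl2) to give the phloroglucinol nitro adduct F3 under the same allylic‑strain control. Both formyl groups are then introduced by Vilsmeier–Haack formylation (POCl3, DMF, EtOAc, 0 °C; aqueous NaOAc), the standard route to diformyl alkylphloroglucinols, which gives 22.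

Second, step 3 (annulation with the acetylenic acceptor): the imine nitrogen may add to the ynoate or the adduct may aza‑annulate instead of hydrolysing. The fallback sets out from 2 and 6 and comes back at 9. The alkene acceptor ethyl (E)‑4‑oxohex‑2‑enoate F1 is made by Wittig reaction of ethyl glyoxylate with 1‑(triphenylphosphoranylidene)butan‑2‑one. The classical alkene version of the chiral‑imine Michael addition/aldol annulation (imine 7 plus F1, aqueous AcOH, NaOEt) gives the enone keto ester as a mixture of 10 and its C1 epimer F2. The mixture is dehydrogenated with DDQ (dioxane, reflux) to the cross‑conjugated dienone 9, which erases C1 before step 4 sets it again.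

Third, step 10 (denitration): secondary nitro groups leave sluggishly and tin hydride at 110 °C may attack the aryl aldehydes. The fallback sets out from 20 and comes back at 23. The nitro group is removed before any aldehyde is present: the phloroglucinol nitro adduct F3 (made as in the fallback for step 9) is denitrated with Bu3SnH/AIBN to the alkylphloroglucinol F4, and Vilsmeier–Haack diformylation of this compound gives 23 directly.

**Further compounds**

F1 | step 3 | ethyl (E)‑4‑oxohex‑2‑enoate | CCOC(=O)/C=C/C(=O)CC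
F2 | step 3 | C1 epimer of keto ester 10 (ester trans to the C10 methyl) | CCOC(=O)[C@@H]1CC(=O)C(C)=C2C[C@@H](C(C)=C)CC[C@]12C
F3 | step 9 | phloroglucinol nitro adduct, 2‑{1‑[diol decalin‑1‑yl]‑3‑methyl‑2‑nitrobutyl}benzene‑1,3,5‑triol (benzylic carbon as in 22) | CC(C)C([N+](=O)[O-])[C@H](c1c(O)cc(O)cc1O)[C@H]1CC[C@@](C)(O)[C@H]2C[C@@H](C(C)(C)O)CC[C@]12C
F4 | step 10 | alkylphloroglucinol, 2‑{(1S)‑1‑[(1R,4R,4aS,6S,8aR)‑4‑hydroxy‑6‑(2‑hydroxypropan‑2‑yl)‑4,8a‑dimethyldecahydronaphthalen‑1‑yl]‑3‑methylbutyl}benzene‑1,3,5‑triol | CC(C)C[C@H](c1c(O)cc(O)cc1O)[C@H]1CC[C@@](C)(O)[C@H]2C[C@@H](C(C)(C)O)CC[C@]12C
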